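Everything rests on disconnecting the ring-fusion bond C5a–C9a (decahydro-1-benzoxepine numbering) shared by the oxepane and cyclohexane rings. The key step exploits the quaternary, methyl-bearing C5a next to the oxygenated C9a: an (E)-γ,γ-disubstituted allylboronate, generated from an allylic chloride beside a tethered aldehyde, undergoes intramolecular allylboration that closes the cyclohexane ring and sets both centres at once. Its precursor is an acyclic chloro aldehyde whose C6/C7 stereodiad, held as an acetonide, comes from nerol by Sharpless epoxidation and anti epoxide opening. The new vinyl group then grows into the oxepane (7-endo epoxide opening), and a B-alkyl Suzuki coupling attaches the cyclohexenyl triflate half.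

Key step: step 9

Remark: locants follow decahydro-1-benzoxepine numbering of the bicyclic half (O1, C2–C5, C5a, C6–C9, C9a); the sense of induction quoted for the catalytic asymmetric steps is assumed to follow the standard model of each catalyst.

Step 1
Reactants: 1 but-2-yn-1-ol
Product: 2 tert-butyl(but-2-yn-1-yloxy)dimethylsilane
Conditions: TBSCl, imidazole, CH2Cl2, rt
Reagents that add atoms: tert-butyldimethylsilyl chloride, CC(C)(C)[Si](C)(C)Cl
Why: Imidazole-mediated silylation of a primary alcohol (silyl ether formation); no stereocentre is involved.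

Step 2
Reactants: 2 tert-butyl(but-2-yn-1-yloxy)dimethylsilane
Product: 4 tert-butyl{[(2E)-3-iodobut-2-en-1-yl]oxy}dimethylsilane, via alkenylzirconocene chloride 3 (not isolated)
Conditions: Cp2Zr(H)Cl (2.2 equiv), THF, 50 °C; then I2, 0 °C
Reagents that add atoms: iodine, II
Why: Syn hydrozirconation of the internal alkyne under equilibrating conditions (excess Cp2Zr(H)Cl, heat) should place zirconium on the less hindered methyl-bearing carbon, and iodinolysis with retention should give the iodide with iodine trans to the CH2O group.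

Step 3
Reactants: 5 nerol
Product: 6 [(2R,3S)-3-methyl-3-(4-methylpent-3-en-1-yl)oxiran-2-yl]methanol
Conditions: Ti(OiPr)4 (0.05 equiv), D-(−)-diethyl tartrate (0.06 equiv), t-BuOOH, 4 Å MS, CH2Cl2, −20 °C
Reagents that add atoms: tert-butyl hydroperoxide, CC(C)(C)OO
Why: Sharpless asymmetric epoxidation is directed by the allylic hydroxyl, so only the 2,3-alkene reacts, and D-(−)-tartrate should deliver oxygen to the face that gives the (2R,3S) epoxide, which fixes the future C7 and, after inversion, C6.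

Step 4
Reactants: 6 [(2R,3S)-3-methyl-3-(4-methylpent-3-en-1-yl)oxiran-2-yl]methanol, 4 tert-butyl{[(2E)-3-iodobut-2-en-1-yl]oxy}dimethylsilane
Product: 9 (2S,3S)-2-[(2E)-4-{[tert-butyl(dimethyl)silyl]oxy}but-2-en-2-yl]-3,7-dimethyloct-6-ene-1,3-diol, via alkenyllithium 7 (not isolated), via alkenylmagnesium bromide 8 (not isolated)
Conditions: 4 (3 equiv), t-BuLi (6 equiv), Et2O, −78 °C; MgBr2·OEt2 (3 equiv), −78 → −30 °C; CuI (0.3 equiv); then 6, −30 → 0 °C; aq. NH4Cl
Reagents that add atoms: none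
Why: Iodine–lithium exchange with retention, transmetalation to magnesium and copper-catalysed SN2 opening of the epoxy alkoxide at the secondary oxirane carbon (the tertiary one is blocked) should give the 1,3-diol with inversion, which sets the future C6 anti to the retained tertiary C–O bond and carries the E alkene through unchanged.

Step 5
Reactants: 9 (2S,3S)-2-[(2E)-4-{[tert-butyl(dimethyl)silyl]oxy}but-2-en-2-yl]-3,7-dimethyloct-6-ene-1,3-diol
Product: 10 tert-butyl(dimethyl){[(2E)-3-[(4S,5S)-2,2,4-trimethyl-4-(4-methylpent-3-en-1-yl)-1,3-dioxan-5-yl]but-2-en-1-yl]oxy}silane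
Conditions: 2,2-dimethoxypropane, PPTS (cat.), CH2Cl2, rt
Reagents that add atoms: 2,2-dimethoxypropane, COC(C)(C)OC
Why: Acid-catalysed transacetalisation ties the primary and tertiary hydroxyls into a 1,3-dioxane, which prevents lactol formation at the later aldehyde stage and leaves the allylic silyl ether intact.

Step 6
Reactants: 10 tert-butyl(dimethyl){[(2E)-3-[(4S,5S)-2,2,4-trimethyl-4-(4-methylpent-3-en-1-yl)-1,3-dioxan-5-yl]but-2-en-1-yl]oxy}silane
Product: 11 (2E)-3-[(4S,5S)-2,2,4-trimethyl-4-(4-methylpent-3-en-1-yl)-1,3-dioxan-5-yl]but-2-en-1-ol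
Conditions: Bu4NF, THF, 0 °C → rt
Reagents that add atoms: none
Why: Fluoride-mediated desilylation of the primary allylic silyl ether does not affect the acetonide or the alkenes.

Step 7
Reactants: 11 (2E)-3-[(4S,5S)-2,2,4-trimethyl-4-(4-methylpent-3-en-1-yl)-1,3-dioxan-5-yl]but-2-en-1-ol
Product: 12 (4S,5S)-5-[(2E)-4-chlorobut-2-en-2-yl]-2,2,4-trimethyl-4-(4-methylpent-3-en-1-yl)-1,3-dioxane
Conditions: N-chlorosuccinimide, Me2S, CH2Cl2, −20 → 0 °C
Reagents that add atoms: N-chlorosuccinimide, O=C1CCC(=O)N1Cl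
Why: Corey–Kim chlorination converts the primary allylic alcohol into the chloride by SN2 displacement of an alkoxysulfonium ion, without allylic transposition or loss of the E geometry.

Step 8
Reactants: 12 (4S,5S)-5-[(2E)-4-chlorobut-2-en-2-yl]-2,2,4-trimethyl-4-(4-methylpent-3-en-1-yl)-1,3-dioxane
Product: 13 3-[(4S,5S)-5-[(2E)-4-chlorobut-2-en-2-yl]-2,2,4-trimethyl-1,3-dioxan-4-yl]propanal
Conditions: O3 (1 equiv), pyridine, CH2Cl2, −78 °C
Reagents that add atoms: ozone, [O-][O+]=O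
Why: Ozonolysis with pyridine as in situ reductant should cleave only the electron-rich, unhindered isopropylidene alkene, because the other trisubstituted alkene is deactivated by the allylic chloride and screened by the dioxane.

Step 9
Reactants: 13 3-[(4S,5S)-5-[(2E)-4-chlorobut-2-en-2-yl]-2,2,4-trimethyl-1,3-dioxan-4-yl]propanal
Product: 16 (4aS,5R,6R,8aS)-5-ethenyl-2,2,5,8a-tetramethylhexahydro-4H-1,3-benzodioxin-6-ol, via allylboronate 14 (not isolated), via pinacol borate 15 (not isolated)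
Conditions: B2pin2 (1.2 equiv), Pd2(dba)3 (2.5 mol %), THF, 60 °C; then aq. NaHCO3
Reagents that add atoms: none
Why: Zerovalent palladium ionises the allylic chloride and B2pin2 transmetalates the π-allyl complex at its primary terminus, which should give the (E)-γ,γ-disubstituted allylboronate 14 with the alkene geometry intact while the aldehyde is left alone. Boronate 14 then adds through its γ-carbon to the tethered aldehyde in a closed, six-membered Zimmerman–Traxler transition state, forming the C5a–C9a bond; the closest known reaction types are the one-pot allylic borylation/carbonyl allylation and the ring-closing allylboration of ω-formyl allylboronates. The cyclohexane ring closes in a 6-exo-trig mode at the carbonyl carbon (the γ-carbon enters the ring, the transposed vinyl group stays outside), through a chair that is trans-fused to the boron-containing chair. The E geometry puts the ring tether equatorial and the methyl axial on the boracycle, so C5a should carry an axial methyl and an equatorial vinyl group and C9a an equatorial oxygen, that is vinyl and hydroxyl trans. The face of attack is set by the existing C6 and C7 centres, because only the chair that places the C7 oxygen, not the C7 methyl, syn-axial to the new axial C5a methyl avoids a methyl/methyl 1,3-diaxial clash. The step needs γ-selectivity and retention of the alkene geometry, which the SE2' course of allylboration, the strain of the eight-membered ring that α-attack would require and the configurational stability of pinacol allylboronates should secure.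

Step 10
Reactants: 16 (4aS,5R,6R,8aS)-5-ethenyl-2,2,5,8a-tetramethylhexahydro-4H-1,3-benzodioxin-6-ol, 17 1-bromo-2-methylprop-1-ene
Product: 19 (4aS,5R,6R,8aS)-2,2,5,8a-tetramethyl-5-(4-methylpent-3-en-1-yl)hexahydro-4H-1,3-benzodioxin-6-ol, via alkylborane 18 (not isolated)
Conditions: 9-BBN (2.5 equiv), THF, 0 → 40 °C; then 17 (3 equiv), Pd(dppf)Cl2 (5 mol %), 3 M aq. NaOH, THF, 60 °C
Reagents that add atoms: none
Why: Anti-Markovnikov hydroboration of the only alkene followed by B-alkyl Suzuki–Miyaura coupling with the alkenyl bromide should extend the vinyl group to the 4-methylpent-3-enyl chain without touching a stereocentre.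

Step 11
Reactants: 19 (4aS,5R,6R,8aS)-2,2,5,8a-tetramethyl-5-(4-methylpent-3-en-1-yl)hexahydro-4H-1,3-benzodioxin-6-ol
Product: 20 (4aS,5R,6R,8aS)-5-{2-[(2R)-3,3-dimethyloxiran-2-yl]ethyl}-2,2,5,8a-tetramethylhexahydro-4H-1,3-benzodioxin-6-ol
Conditions: D-fructose-derived Shi ketone (0.3 equiv), KHSO5 (as Oxone), K2CO3, Bu4NHSO4, MeCN/dimethoxymethane/aq. borate buffer (pH 10.5), 0 °C
Reagents that add atoms: potassium peroxymonosulfate, [K+].[O-]S(=O)(=O)OO
Why: Shi epoxidation (chiral dioxirane, spiro transition state) of the trisubstituted alkene is reagent-controlled, and the D-fructose-derived ketone should give the (R)-epoxide, which fixes C3.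

Step 12
Reactants: 20 (4aS,5R,6R,8aS)-5-{2-[(2R)-3,3-dimethyloxiran-2-yl]ethyl}-2,2,5,8a-tetramethylhexahydro-4H-1,3-benzodioxin-6-ol
Product: 21 isopropylidene acetal (C7 oxygen to C6 CH2O) of (3R,5aR,6S,7S,9aR)-6-(hydroxymethyl)-2,2,5a,7-tetramethyl-3-{[tri(propan-2-yl)silyl]oxy}decahydro-1-benzoxepin-7-ol
Conditions: TIPSOTf (1.5 equiv), 2,6-lutidine, MeNO2, 0 °C
Reagents that add atoms: triisopropylsilyl trifluoromethanesulfonate, CC(C)[Si](OS(=O)(=O)C(F)(F)F)(C(C)C)C(C)C
Why: Silyl triflate activation of the trisubstituted epoxide in a polar, non-nucleophilic medium should direct the C9a hydroxyl to the tertiary, more cation-stabilising carbon (7-endo epoxide opening), which closes the oxepane without touching the C3–O bond, so C3 stays R and its oxygen emerges as the silyl ether.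

Step 13
Reactants: 21 isopropylidene acetal of the diol 22
Product: 22 (3R,5aR,6S,7S,9aR)-6-(hydroxymethyl)-2,2,5a,7-tetramethyl-3-{[tri(propan-2-yl)silyl]oxy}decahydro-1-benzoxepin-7-ol
Conditions: PPTS, MeOH, 40 °C
Reagents that add atoms: none
Why: Mild acid-catalysed acetal exchange removes the strained 1,3-dioxane acetonide while the hindered triisopropylsilyl ether survives.

Step 14
Reactants: 22 (3R,5aR,6S,7S,9aR)-6-(hydroxymethyl)-2,2,5a,7-tetramethyl-3-{[tri(propan-2-yl)silyl]oxy}decahydro-1-benzoxepin-7-ol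
Product: 23 (3R,5aR,6R,7S,9aR)-7-hydroxy-2,2,5a,7-tetramethyl-3-{[tri(propan-2-yl)silyl]oxy}decahydro-1-benzoxepine-6-carbaldehyde
Conditions: Dess–Martin periodinane, NaHCO3, CH2Cl2, 0 °C → rt
Reagents that add atoms: none
Why: Dess–Martin oxidation of the primary alcohol under buffered conditions; the tertiary alcohol cannot be oxidised, and the equatorial formyl group at C6 is the thermodynamically preferred epimer.

Step 15
Reactants: 23 (3R,5aR,6R,7S,9aR)-7-hydroxy-2,2,5a,7-tetramethyl-3-{[tri(propan-2-yl)silyl]oxy}decahydro-1-benzoxepine-6-carbaldehyde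
Product: 24 (3R,5aR,6R,7S,9aR)-6-ethenyl-2,2,5a,7-tetramethyl-3-{[tri(propan-2-yl)silyl]oxy}decahydro-1-benzoxepin-7-ol
Conditions: Ph3PCH3Br, KN(SiMe3)2, THF, 0 °C; then 23, −78 → 0 °C
Reagents that add atoms: methyltriphenylphosphonium bromide, C[P+](c1ccccc1)(c1ccccc1)c1ccccc1.[Br-]
Why: Wittig methylenation of the hindered aldehyde with the non-stabilised ylide, which is too weak a base to deprotonate the tertiary alcohol and so should not trigger retro-aldol cleavage.

Step 16
Reactants: 25 2-methylcyclohexane-1,3-dione, 26 3-bromoprop-1-ene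
Product: 27 2-methyl-2-(prop-2-en-1-yl)cyclohexane-1,3-dione
Conditions: 1 M aq. NaOH, rt
Reagents that add atoms: none
Why: C-alkylation of the cyclic 1,3-diketone enolate with allyl bromide builds the quaternary carbon as a prochiral centre.

Step 17
Reactants: 27 2-methyl-2-(prop-2-en-1-yl)cyclohexane-1,3-dione
Product: 28 (2R,3R)-3-hydroxy-2-methyl-2-(prop-2-en-1-yl)cyclohexan-1-one
Conditions: (S)-2-methyl-CBS-oxazaborolidine (0.2 equiv), catecholborane (1.1 equiv), toluene, −78 → −50 °C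
Reagents that add atoms: none
Why: Corey–Bakshi–Shibata reduction desymmetrises the dione: the (S)-oxazaborolidine should give the (R)-carbinol with the quaternary carbon as the large group, and hydride should enter the carbonyl whose reactive face lies anti to the larger allyl group, so the hydroxyl ends up cis to allyl and C2 becomes R.

Step 18
Reactants: 28 (2R,3R)-3-hydroxy-2-methyl-2-(prop-2-en-1-yl)cyclohexan-1-one
Product: 29 (2R,3R)-3-{[tert-butyl(dimethyl)silyl]oxy}-2-methyl-2-(prop-2-en-1-yl)cyclohexan-1-one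
Conditions: TBSOTf, 2,6-lutidine, CH2Cl2, 0 °C
Reagents that add atoms: tert-butyldimethylsilyl trifluoromethanesulfonate, CC(C)(C)[Si](C)(C)OS(=O)(=O)C(F)(F)F
Why: Silyl ether formation on the hindered secondary alcohol blocks retro-aldol opening of the β-hydroxy ketone in the enolate steps that follow.

Step 19
Reactants: 29 (2R,3R)-3-{[tert-butyl(dimethyl)silyl]oxy}-2-methyl-2-(prop-2-en-1-yl)cyclohexan-1-one
Product: 31 (2R,3R,6RS)-3-{[tert-butyl(dimethyl)silyl]oxy}-2,6-dimethyl-2-(prop-2-en-1-yl)cyclohexan-1-one, via lithium enolate 30 (not isolated)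
Conditions: LiN(iPr)2, THF, −78 °C; MeI, −78 → −20 °C
Reagents that add atoms: iodomethane, CI
Why: Kinetic enolate alkylation; only C6 carries α-hydrogens, so the 6-methyl ketone should form, and its new centre is lost in the next step.

Step 20
Reactants: 31 (2R,3R,6RS)-3-{[tert-butyl(dimethyl)silyl]oxy}-2,6-dimethyl-2-(prop-2-en-1-yl)cyclohexan-1-one
Product: 33 (5R,6R)-5-{[tert-butyl(dimethyl)silyl]oxy}-2,6-dimethyl-6-(prop-2-en-1-yl)cyclohex-1-en-1-yl trifluoromethanesulfonate, via potassium enolate 32 (not isolated)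
Conditions: KN(SiMe3)2, THF, −78 °C; PhNTf2, −78 → 0 °C
Reagents that add atoms: N-phenylbis(trifluoromethanesulfonimide), O=S(=O)(N(c1ccccc1)S(=O)(=O)C(F)(F)F)C(F)(F)F
Why: Deprotonation of the remaining tertiary α-hydrogen gives the only possible, tetrasubstituted enolate, which is trapped on oxygen (enol triflate formation).

Step 21
Reactants: 33 (5R,6R)-5-{[tert-butyl(dimethyl)silyl]oxy}-2,6-dimethyl-6-(prop-2-en-1-yl)cyclohex-1-en-1-yl trifluoromethanesulfonate, 34 2-methylbut-3-en-2-ol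
Product: 35 (5R,6R)-5-{[tert-butyl(dimethyl)silyl]oxy}-6-[(2E)-4-hydroxy-4-methylpent-2-en-1-yl]-2,6-dimethylcyclohex-1-en-1-yl trifluoromethanesulfonate
Conditions: 34 (10 equiv), second-generation Grubbs catalyst (5 mol %), CH2Cl2, 40 °C
Reagents that add atoms: none
Why: Olefin cross-metathesis between the unhindered allyl group and the slowly homodimerising tertiary allylic alcohol should give the E-disubstituted alkene, while the enol triflate and the tetrasubstituted alkene are inert to the ruthenium carbene.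

Step 22
Reactants: 24 (3R,5aR,6R,7S,9aR)-6-ethenyl-2,2,5a,7-tetramethyl-3-{[tri(propan-2-yl)silyl]oxy}decahydro-1-benzoxepin-7-ol, 35 (5R,6R)-5-{[tert-butyl(dimethyl)silyl]oxy}-6-[(2E)-4-hydroxy-4-methylpent-2-en-1-yl]-2,6-dimethylcyclohex-1-en-1-yl trifluoromethanesulfonate
Product: 37 (3R,5aR,6R,7S,9aR)-6-{2-[(5R,6S)-5-{[tert-butyl(dimethyl)silyl]oxy}-6-[(2E)-4-hydroxy-4-methylpent-2-en-1-yl]-2,6-dimethylcyclohex-1-en-1-yl]ethyl}-2,2,5a,7-tetramethyl-3-{[tri(propan-2-yl)silyl]oxy}decahydro-1-benzoxepin-7-ol, via alkylborane 36 (not isolated)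
Conditions: 24, 9-BBN (3 equiv), THF, rt → 40 °C; 3 M aq. K3PO4; then 35, Pd(dppf)Cl2 (10 mol %), AsPh3, DMF, 45 °C
Reagents that add atoms: none
Why: Terminal hydroboration of the only alkene of 24 and B-alkyl Suzuki–Miyaura coupling with the enol triflate (oxidative addition of zerovalent palladium, transmetalation of the borate, reductive elimination) should join the halves with the tetrasubstituted alkene in place.

Step 23
Reactants: 37 the bis-silyl ether of the target
Product: 38 target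
Conditions: Bu4NF (excess), THF, 60 °C
Reagents that add atoms: none
Why: Fluoride-mediated desilylation removes both silyl ethers under non-acidic conditions, which spares the tertiary allylic alcohol and the tetrasubstituted alkene.

Compound list

1 | but-2-yn-1-ol | CC#CCO | starting material
2 | tert-butyl(but-2-yn-1-yloxy)dimethylsilane | CC#CCO[Si](C)(C)C(C)(C)C | intermediate
3 | chlorobis(cyclopentadienyl)[(2E)-4-(tert-butyldimethylsilyloxy)but-2-en-2-yl]zirconium (Zr trans to CH2O; cyclopentadienyl rings drawn σ-bound) | Cl[Zr](C1C=CC=C1)(C1C=CC=C1)/C(C)=C/CO[Si](C)(C)C(C)(C)C | intermediate (not isolated)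
4 | tert-butyl{[(2E)-3-iodobut-2-en-1-yl]oxy}dimethylsilane | I/C(C)=C/CO[Si](C)(C)C(C)(C)C | intermediate
5 | nerol, (2Z)-3,7-dimethylocta-2,6-dien-1-ol | CC(C)=CCC/C(C)=C\CO | starting material
6 | [(2R,3S)-3-methyl-3-(4-methylpent-3-en-1-yl)oxiran-2-yl]methanol | OC[C@H]1O[C@@]1(C)CCC=C(C)C | intermediate
7 | [(2Z)-4-(tert-butyldimethylsilyloxy)but-2-en-2-yl]lithium (Li trans to CH2O) | [Li]/C(C)=C/CO[Si](C)(C)C(C)(C)C | intermediate (not isolated)
8 | bromo[(2E)-4-(tert-butyldimethylsilyloxy)but-2-en-2-yl]magnesium | Br[Mg]/C(C)=C/CO[Si](C)(C)C(C)(C)C | intermediate (not isolated)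
9 | (2S,3S)-2-[(2E)-4-{[tert-butyl(dimethyl)silyl]oxy}but-2-en-2-yl]-3,7-dimethyloct-6-ene-1,3-diol | OC[C@@H]([C@@](C)(O)CCC=C(C)C)/C(C)=C/CO[Si](C)(C)C(C)(C)C | intermediate
10 | tert-butyl(dimethyl){[(2E)-3-[(4S,5S)-2,2,4-trimethyl-4-(4-methylpent-3-en-1-yl)-1,3-dioxan-5-yl]but-2-en-1-yl]oxy}silane | CC1(C)OC[C@H](/C(C)=C/CO[Si](C)(C)C(C)(C)C)[C@](C)(CCC=C(C)C)O1 | intermediate
11 | (2E)-3-[(4S,5S)-2,2,4-trimethyl-4-(4-methylpent-3-en-1-yl)-1,3-dioxan-5-yl]but-2-en-1-ol | CC1(C)OC[C@H](/C(C)=C/CO)[C@](C)(CCC=C(C)C)O1 | intermediate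
12 | (4S,5S)-5-[(2E)-4-chlorobut-2-en-2-yl]-2,2,4-trimethyl-4-(4-methylpent-3-en-1-yl)-1,3-dioxane | CC1(C)OC[C@H](/C(C)=C/CCl)[C@](C)(CCC=C(C)C)O1 | intermediate
13 | 3-[(4S,5S)-5-[(2E)-4-chlorobut-2-en-2-yl]-2,2,4-trimethyl-1,3-dioxan-4-yl]propanal | CC1(C)OC[C@H](/C(C)=C/CCl)[C@](C)(CCC=O)O1 | intermediate
14 | 3-[(4S,5S)-2,2,4-trimethyl-5-[(2E)-4-(4,4,5,5-tetramethyl-1,3,2-dioxaborolan-2-yl)but-2-en-2-yl]-1,3-dioxan-4-yl]propanal | CC1(C)OC[C@H](/C(C)=C/CB2OC(C)(C)C(C)(C)O2)[C@](C)(CCC=O)O1 | intermediate (not isolated)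
15 | 2-{[(4aS,5R,6R,8aS)-5-ethenyl-2,2,5,8a-tetramethylhexahydro-4H-1,3-benzodioxin-6-yl]oxy}-4,4,5,5-tetramethyl-1,3,2-dioxaborolane | CC1(C)OC[C@@H]2[C@@](C)(C=C)[C@H](OB3OC(C)(C)C(C)(C)O3)CC[C@]2(C)O1 | intermediate (not isolated)
16 | (4aS,5R,6R,8aS)-5-ethenyl-2,2,5,8a-tetramethylhexahydro-4H-1,3-benzodioxin-6-ol | CC1(C)OC[C@@H]2[C@@](C)(C=C)[C@H](O)CC[C@]2(C)O1 | intermediate
17 | 1-bromo-2-methylprop-1-ene | CC(C)=CBr | starting material
18 | 9-{2-[(4aS,5R,6R,8aS)-6-hydroxy-2,2,5,8a-tetramethylhexahydro-4H-1,3-benzodioxin-5-yl]ethyl}-9-borabicyclo[3.3.1]nonane | CC1(C)OC[C@@H]2[C@@](C)(CCB3C4CCCC3CCC4)[C@H](O)CC[C@]2(C)O1 | intermediate (not isolated)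
19 | (4aS,5R,6R,8aS)-2,2,5,8a-tetramethyl-5-(4-methylpent-3-en-1-yl)hexahydro-4H-1,3-benzodioxin-6-ol | CC1(C)OC[C@@H]2[C@@](C)(CCC=C(C)C)[C@H](O)CC[C@]2(C)O1 | intermediate
20 | (4aS,5R,6R,8aS)-5-{2-[(2R)-3,3-dimethyloxiran-2-yl]ethyl}-2,2,5,8a-tetramethylhexahydro-4H-1,3-benzodioxin-6-ol | CC1(C)OC[C@@H]2[C@@](C)(CC[C@H]3OC3(C)C)[C@H](O)CC[C@]2(C)O1 | intermediate
21 | isopropylidene acetal (C7 oxygen to C6 CH2O) of 22, with the C3 triisopropylsilyl ether | CC1(C)OC[C@@H]2[C@@]3(C)CC[C@@H](O[Si](C(C)C)(C(C)C)C(C)C)C(C)(C)O[C@@H]3CC[C@]2(C)O1 | intermediate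
22 | (3R,5aR,6S,7S,9aR)-6-(hydroxymethyl)-2,2,5a,7-tetramethyl-3-{[tri(propan-2-yl)silyl]oxy}decahydro-1-benzoxepin-7-ol | OC[C@@H]1[C@@]2(C)CC[C@@H](O[Si](C(C)C)(C(C)C)C(C)C)C(C)(C)O[C@@H]2CC[C@]1(C)O | intermediate
23 | (3R,5aR,6R,7S,9aR)-7-hydroxy-2,2,5a,7-tetramethyl-3-{[tri(propan-2-yl)silyl]oxy}decahydro-1-benzoxepine-6-carbaldehyde | O=C[C@@H]1[C@@]2(C)CC[C@@H](O[Si](C(C)C)(C(C)C)C(C)C)C(C)(C)O[C@@H]2CC[C@]1(C)O | intermediate
24 | (3R,5aR,6R,7S,9aR)-6-ethenyl-2,2,5a,7-tetramethyl-3-{[tri(propan-2-yl)silyl]oxy}decahydro-1-benzoxepin-7-ol | C=C[C@@H]1[C@@]2(C)CC[C@@H](O[Si](C(C)C)(C(C)C)C(C)C)C(C)(C)O[C@@H]2CC[C@]1(C)O | intermediate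
25 | 2-methylcyclohexane-1,3-dione | CC1C(=O)CCCC1=O | starting material
26 | 3-bromoprop-1-ene (allyl bromide) | C=CCBr | starting material
27 | 2-methyl-2-(prop-2-en-1-yl)cyclohexane-1,3-dione | C=CCC1(C)C(=O)CCCC1=O | intermediate
28 | (2R,3R)-3-hydroxy-2-methyl-2-(prop-2-en-1-yl)cyclohexan-1-one | O=C1[C@](C)(CC=C)[C@H](O)CCC1 | intermediate
29 | (2R,3R)-3-{[tert-butyl(dimethyl)silyl]oxy}-2-methyl-2-(prop-2-en-1-yl)cyclohexan-1-one | O=C1[C@](C)(CC=C)[C@H](O[Si](C)(C)C(C)(C)C)CCC1 | intermediate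
30 | lithium (5R,6R)-5-{[tert-butyl(dimethyl)silyl]oxy}-6-methyl-6-(prop-2-en-1-yl)cyclohex-1-en-1-olate | [Li]OC1=CCC[C@@H](O[Si](C)(C)C(C)(C)C)[C@@]1(C)CC=C | intermediate (not isolated)
31 | (2R,3R,6RS)-3-{[tert-butyl(dimethyl)silyl]oxy}-2,6-dimethyl-2-(prop-2-en-1-yl)cyclohexan-1-one | O=C1[C@](C)(CC=C)[C@H](O[Si](C)(C)C(C)(C)C)CCC1C | intermediate
32 | potassium (5R,6R)-5-{[tert-butyl(dimethyl)silyl]oxy}-2,6-dimethyl-6-(prop-2-en-1-yl)cyclohex-1-en-1-olate | [K]OC1=C(C)CC[C@@H](O[Si](C)(C)C(C)(C)C)[C@@]1(C)CC=C | intermediate (not isolated)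
33 | (5R,6R)-5-{[tert-butyl(dimethyl)silyl]oxy}-2,6-dimethyl-6-(prop-2-en-1-yl)cyclohex-1-en-1-yl trifluoromethanesulfonate | CC1=C(OS(=O)(=O)C(F)(F)F)[C@](C)(CC=C)[C@H](O[Si](C)(C)C(C)(C)C)CC1 | intermediate
34 | 2-methylbut-3-en-2-ol | CC(C)(O)C=C | starting material
35 | (5R,6R)-5-{[tert-butyl(dimethyl)silyl]oxy}-6-[(2E)-4-hydroxy-4-methylpent-2-en-1-yl]-2,6-dimethylcyclohex-1-en-1-yl trifluoromethanesulfonate | CC1=C(OS(=O)(=O)C(F)(F)F)[C@](C)(C/C=C/C(C)(C)O)[C@H](O[Si](C)(C)C(C)(C)C)CC1 | intermediate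
36 | 9-{2-[(3R,5aR,6R,7S,9aR)-7-hydroxy-2,2,5a,7-tetramethyl-3-{[tri(propan-2-yl)silyl]oxy}decahydro-1-benzoxepin-6-yl]ethyl}-9-borabicyclo[3.3.1]nonane | B1(CC[C@@H]2[C@@]3(C)CC[C@@H](O[Si](C(C)C)(C(C)C)C(C)C)C(C)(C)O[C@@H]3CC[C@]2(C)O)C2CCCC1CCC2 | intermediate (not isolated)
37 | (3R,5aR,6R,7S,9aR)-6-{2-[(5R,6S)-5-{[tert-butyl(dimethyl)silyl]oxy}-6-[(2E)-4-hydroxy-4-methylpent-2-en-1-yl]-2,6-dimethylcyclohex-1-en-1-yl]ethyl}-2,2,5a,7-tetramethyl-3-{[tri(propan-2-yl)silyl]oxy}decahydro-1-benzoxepin-7-ol | CC1=C(CC[C@@H]2[C@@]3(C)CC[C@@H](O[Si](C(C)C)(C(C)C)C(C)C)C(C)(C)O[C@@H]3CC[C@]2(C)O)[C@](C)(C/C=C/C(C)(C)O)[C@H](O[Si](C)(C)C(C)(C)C)CC1 | intermediate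
38 | (3R,5aR,6R,7S,9aR)-6-{2-[(5R,6S)-5-hydroxy-6-[(2E)-4-hydroxy-4-methylpent-2-en-1-yl]-2,6-dimethylcyclohex-1-en-1-yl]ethyl}-2,2,5a,7-tetramethyldecahydro-1-benzoxepine-3,7-diol | CC1=C(CC[C@@H]2[C@@]3(C)CC[C@@H](O)C(C)(C)O[C@@H]3CC[C@]2(C)O)[C@](C)(C/C=C/C(C)(C)O)[C@H](O)CC1 | target

Total step count: 23. Longest linear sequence: 16 steps (1 → 2 → 4 → 9 → 10 → 11 → 12 → 13 → 16 → 19 → 20 → 21 → 22 → 23 → 24 → 37 → 38, that is steps 1, 2, 4–15, 22 and 23). Epoxide 6 is made from nerol 5 in one step (step 3) and joins this chain at step 4; the triflate 35 takes 6 steps (steps 16–21) and joins at step 22.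

Steps most likely to fail

Step 9. The E geometry of the allyl unit may erode at the π-allylpalladium stage, or the free aldehyde may interfere with the palladium/diboron couple, which would lower conversion or deliver the C9a epimer. The fallback separates borylation from ring closure. It sets out from 13: NaBH4 (MeOH, 0 °C) would give the chloro alcohol 3-[(4S,5S)-5-[(2E)-4-chlorobut-2-en-2-yl]-2,2,4-trimethyl-1,3-dioxan-4-yl]propan-1-ol F1. Borylation (B2pin2, Pd2(dba)3, THF, 60 °C) would then give the isolable allylboronate alcohol F2, whose alkene geometry can be checked. Dess–Martin oxidation would release aldehyde 14 under neutral, metal-free conditions, and 14 should cyclise to 15; hydrolysis returns to the route at 16.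

Step 12. The C9a hydroxyl may attack the secondary epoxide carbon (6-exo, giving a tetrahydropyran) instead of the tertiary one, or the acetonide may be lost to the silyl triflate. The fallback replaces epoxide opening by a Markovnikov 7-exo alkoxylation of an alkene, where the regiochemistry is not in doubt. It sets out from 20: diethylaluminium 2,2,6,6-tetramethylpiperidide (toluene, 0 °C) would isomerise the epoxide, with retention at C3, to the allylic alcohol F3. Hg(OCOCF3)2 (CH2Cl2, 0 °C) would close the oxepane at the tertiary alkene carbon to give the organomercurial F4, and NaBH4/NaOH would reduce it to the oxepanol F5. TIPSOTf/2,6-lutidine would then return to the route at 21.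

Step 4. The hindered 1-methylalkenyl copper reagent may open the trisubstituted epoxide slowly or unselectively (elimination to an allylic alcohol, bromohydrin formation or recovery of 6). The fallback delivers a small vinyl group and builds the trisubstituted alkene afterwards. It sets out from 6: CH2=CHMgBr/CuI (THF, −20 °C) would give the vinyl diol (2S,3S)-2-ethenyl-3,7-dimethyloct-6-ene-1,3-diol F6, and 2,2-dimethoxypropane/PPTS would give its acetonide F7. Wacker oxidation (PdCl2, CuCl, O2, DMF/H2O) would give the methyl ketone F8. Horner–Wadsworth–Emmons olefination with triethyl phosphonoacetate (NaH, THF) would give the (E)-enoate F9, and (i-Bu)2AlH (CH2Cl2, −78 °C) would return to the route at 11.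

Further compounds

F1 | step 9 | 3-[(4S,5S)-5-[(2E)-4-chlorobut-2-en-2-yl]-2,2,4-trimethyl-1,3-dioxan-4-yl]propan-1-ol | CC1(C)OC[C@H](/C(C)=C/CCl)[C@](C)(CCCO)O1
F2 | step 9 | 3-[(4S,5S)-2,2,4-trimethyl-5-[(2E)-4-(4,4,5,5-tetramethyl-1,3,2-dioxaborolan-2-yl)but-2-en-2-yl]-1,3-dioxan-4-yl]propan-1-ol | CC1(C)OC[C@H](/C(C)=C/CB2OC(C)(C)C(C)(C)O2)[C@](C)(CCCO)O1
F3 | step 12 | (4aS,5R,6R,8aS)-5-[(3R)-3-hydroxy-4-methylpent-4-en-1-yl]-2,2,5,8a-tetramethylhexahydro-4H-1,3-benzodioxin-6-ol | CC1(C)OC[C@@H]2[C@@](C)(CC[C@@H](O)C(C)=C)[C@H](O)CC[C@]2(C)O1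
F4 | step 12 | C2-(trifluoroacetoxymercuriomethyl) analogue of F5 (both C2 epimers) | CC1(C)OC[C@@H]2[C@@]3(C)CC[C@@H](O)C(C)(C[Hg]OC(=O)C(F)(F)F)O[C@@H]3CC[C@]2(C)O1
F5 | step 12 | C3 alcohol of 21 (21 without the silyl group) | CC1(C)OC[C@@H]2[C@@]3(C)CC[C@@H](O)C(C)(C)O[C@@H]3CC[C@]2(C)O1
F6 | step 4 | (2S,3S)-2-ethenyl-3,7-dimethyloct-6-ene-1,3-diol | OC[C@@H]([C@@](C)(O)CCC=C(C)C)C=C
F7 | step 4 | (4S,5S)-5-ethenyl-2,2,4-trimethyl-4-(4-methylpent-3-en-1-yl)-1,3-dioxane | CC1(C)OC[C@H](C=C)[C@](C)(CCC=C(C)C)O1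
F8 | step 4 | 1-[(4S,5S)-2,2,4-trimethyl-4-(4-methylpent-3-en-1-yl)-1,3-dioxan-5-yl]ethan-1-one | CC1(C)OC[C@H](C(C)=O)[C@](C)(CCC=C(C)C)O1
F9 | step 4 | ethyl (2E)-3-[(4S,5S)-2,2,4-trimethyl-4-(4-methylpent-3-en-1-yl)-1,3-dioxan-5-yl]but-2-enoate | CC1(C)OC[C@H](/C(C)=C/C(=O)OCC)[C@](C)(CCC=C(C)C)O1
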